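The readings come from a simulation for an exercise; noise was put on by code.

**Falling rate.** In the west run G disappeared faster at the start than late: 0.00600 /min of the charge up to 6.00 min, but 0.00147 /min between 50.0 min and 90.0 min, a factor 4.07.

| setting | west | flask |
|---|---|---|
| G | 0.033 M | 0.022 M |
| X | 10 mol% | 10 mol% |
| remark | run made earlier |  |
| time |  | 8.0 h |

west run (percent of the G charged)

| time / min | L / % | Q / % | G / % |
|---|---|---|---|
| 6.00 | 0 | 2.6 | 96.4 |
| 20.0 | 1.3 | 7.8 | 88.6 |
| 30.0 | 1.7 | 9.9 | 85.4 |
| 50.0 | 1.8 | 12.4 | 81.1 |
| 80.0 | 2.5 | 14.9 | 77.1 |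
| 90.0 | 3.6 | 15.4 | 75.2 |

(readings scatter by 0.5 percentage points)

- no earlier run changes the charge of X; that part of a forecast is a guess

- ratio of L to Q at 4.0 min
- ratio of L to Q at 8.0 h
- which of L and Q there is more of at 8.0 h

**Two brakes.** If the rate follows G, the drop in G gives a factor 1.28. That leaves a larger factor, 3.18, for failing X (catalyst deactivation) or a way back, and we do not try to separate the two.

**The budget.** We let the rate fade exponentially, with fade time τ = 47.8 min. Integrated, the rate delivers a budget B, the start rate r times τ, the whole loss of G under that fade: 28.7%. The west run had lost 24.8% by 90.0 min, so by this reckoning 3.85% remained.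

**This flask.** We assume that, at equal loading, rates scale with the charge. Then τ becomes 71.6 min, B stays, and nearly all of it is delivered by 8.0 h. With Q held at its last west reading and the remainder going to L, we put L/Q in this flask at 0.484 as a high estimate, up from the last west reading of 0.234, so we expect Q ahead. For 4.0 min we commit to nothing: L read 0% at 6.00 min, with scatter 0.5 percentage points.

**The forecast.** It gave 0.13 at 4.0 min, 0.3 at 8.0 h and Q ahead: “Sequential leakage could raise that considerably”.

**The result.** This flask gives L/Q 0.0287 at 4.0 min and 0.316 at 8.0 h, less than our estimate, with L 5.42% against Q 17.1%. By 8.0 h this flask had lost 32.5% of its G, more than B.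

    G + X ⇌ Q + X, rate k1*[G]*[X] forward; the back reaction follows from the equilibrium constant (K = 0.270, k = 96.0 /M/h)
    Q + X ⇌ L + X, rate k2*[X]*[Q] forward; the back reaction follows from the equilibrium constant (K = 1.90, k = 15.0 /M/h)
    L + X ⇌ E + X, rate k3*[X]*[L] forward; the back reaction follows from the equilibrium constant (K = 0.0950, k = 320 /M/h)
    E + X ⇌ G + X, rate k4*[X]*[E] forward; the back reaction follows from the equilibrium constant (k = 260 /M/h)
    G + X → Z (k = 20.0 /M/h)

**Neighbour flask.** For the neighbour flask with 0.0088 M of G, τ becomes 179 min, so B yields 26.7% by 8.0 h. That neighbour flask lost 27.5% of its G by 8.0 h.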